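**The question.** What share of L plus E is L in the flask with the full equivalent of D, at 5.0 s, 2.0 min and 40 min?

| setting | north-east | south-west | flask |
|---|---|---|---|
| Q | 0.015 M | 0.015 M | 0.015 M |
| D | 0.50 equiv | 0.75 equiv | 1.00 equiv |
| remark | run made earlier | run made earlier |  |
| time |  |  | 40 min |

| run | time / min | L / % | E / % |
|---|---|---|---|
| north-east | 10.0 | 18.2 | 31.8 |
| north-east | 20.0 | 17.9 | 31.4 |
| north-east | 30.0 | 18.0 | 31.2 |
| north-east | 40.0 | 18.6 | 31.6 |
| north-east | 50.0 | 18.3 | 31.2 |
| south-west | 4.00 | 32.8 | 41.4 |
| south-west | 12.0 | 33.6 | 41.7 |
| south-west | 20.0 | 33.0 | 42.6 |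
| south-west | 30.0 | 33.4 | 42.1 |
| south-west | 50.0 | 33.0 | 41.6 |

(scatter of a reading: 0.5 percentage points)

- share of L in L plus E at 5.0 s
- share of L in L plus E at 2.0 min
- share of L in L plus E at 40 min

- D is a solid; its amount is given per volume of the solution
- at the start none of D is in solution

**The plateaus.** Taking mean plateaus, L plus E stands at 49.6% of the charge in the north-east run and 75.0% in the south-west run. These match the equivalents of D, so D is the limiting reagent in both runs.

**The puzzle.** L's share of the product is 36.7% in the north-east run and 44.2% in the south-west run. Yet L takes 58.9% of the product added between them. Both hold. The share averages over all product made, while the marginal share is the L gained per L plus E gained between two flasks.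

**Our reckoning.** Suppose the remaining charge goes at this marginal share. Then L reaches 47.9% of the charge at 40 min. We hold this low, since the marginal share stands above the north-east share. No reading stands before 4.00 min, so we commit to no figure for the early times.

**The forecast.** It gives 27%, 47% and 54%, on the ground that “L is favoured as Q falls”. At 40 min it stands 6.1 percentage points above our reckoning.

**The result.** The flask gives 7.40%, 46.7% and 50.4%.

    Q ⇌ Z (K = 5.20, k = 0.0110 s⁻¹)
    D ⇌ X, rate k2*(cs2 - [X]) while solid is left; crystals form when [X] > cs2 (solubility = 1.10 mM, k = 0.560 s⁻¹)
    Q + X → E (k = 12.0 M⁻¹ s⁻¹)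
    X + Z → L (k = 30.0 M⁻¹ s⁻¹)

**Rates and steps.** The half-life of Q by its loss to Z, forward rate alone, is 1.1 min, longer than 5.0 s. In the flask at 0.780 min, Q goes to Z 1.1 times as fast as it makes E, again by the forward rate alone. From the south-west plateau to this flask at 40 min, the marginal share comes to 69.0%, above the reading between the runs. The neighbour flask with 0.250 equiv of D has a share of 25.4% at 40 min, and from it to the north-east plateau the marginal share is 48.1%.

(All runs were generated by integration with made-up constants; noise was put on by code.)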